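**Assumption:** the SMILES has no stereocentre and gives no descriptor for the hindered biaryl axis, so the compound is made as drawn, with the axis formed without control (racemic).

## Retrosynthetic overview

1. Target ⇐ four-fold O-debenzylation of a tetrabenzyl biflavone.
2. Pyranone ring of the 8-linked (4-methoxyphenyl) flavone ⇐ oxidative cyclisation of a 2'-hydroxychalcone ⇐ key intermolecular Claisen–Schmidt aldol of a biaryl methyl ketone with 4-methoxybenzaldehyde.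
3. Biaryl methyl ketone ⇐ Suzuki–Miyaura coupling of a 6-iodoflavone with an acetophenone boronate, the two flanking phenols masked as small MOM ethers.
4. 6-Iodoflavone ⇐ a first aldol/oxidative cyclisation, chelation-controlled 5-O-debenzylation and iodination ortho to the free 5-OH; the boronate ⇐ ortho-iodination and borylation of the same dibenzyl phloroacetophenone.
5. Ring order: both A rings come intact from phloroacetophenone; pyranone ring of the 6-linked unit first, biaryl bond second, pyranone ring of the 8-linked unit last.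

## Route

**Step 1**
Reactants: 1 2',4',6'-trihydroxyacetophenone
Product: 2 1-[2,4-bis(benzyloxy)-6-hydroxyphenyl]ethan-1-one
Conditions: BnBr (2.05 equiv), K2CO3 (2.2 equiv), DMF, 0 °C → rt
Reagents that add atoms: benzyl bromide, BrCc1ccccc1
Why: Williamson etherification alkylates the two most acidic phenols, while the last ortho-OH is held in a hydrogen bond to the ketone and stays free.

**Step 2**
Reactants: 2 1-[2,4-bis(benzyloxy)-6-hydroxyphenyl]ethan-1-one; 3 4-(benzyloxy)benzaldehyde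
Product: 5 (2E)-1-[2,4-bis(benzyloxy)-6-hydroxyphenyl]-3-[4-(benzyloxy)phenyl]prop-2-en-1-one, via aldol adduct 4 (not isolated)
Conditions: KOH (50% aq, 10 equiv), EtOH/THF, rt, 48 h; then 1 M HCl
Reagents that add atoms: none
Why: Claisen–Schmidt aldol condensation of a methyl ketone with a non-enolisable aldehyde, the racemic aldol adduct dehydrating (E1cB) to the conjugated E-chalcone.

**Step 3**
Reactants: 5 (2E)-1-[2,4-bis(benzyloxy)-6-hydroxyphenyl]-3-[4-(benzyloxy)phenyl]prop-2-en-1-one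
Product: 7 5,7-bis(benzyloxy)-2-[4-(benzyloxy)phenyl]-4H-chromen-4-one, via flavanone 6 (not isolated)
Conditions: I2 (0.1 equiv), DMSO, 130 °C; aq Na2S2O3 work-up
Reagents that add atoms: none
Why: Oxidative cyclisation of a 2'-hydroxychalcone by oxa-Michael closure to the racemic flavanone and iodine-mediated dehydrogenation, DMSO reoxidising HI; benzyl ethers survive.

**Step 4**
Reactants: 7 5,7-bis(benzyloxy)-2-[4-(benzyloxy)phenyl]-4H-chromen-4-one
Product: 8 7-(benzyloxy)-2-[4-(benzyloxy)phenyl]-5-hydroxy-4H-chromen-4-one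
Conditions: MgBr2·OEt2 (3 equiv), toluene/Et2O, reflux; 1 M HCl work-up
Reagents that add atoms: none
Why: Chelation-controlled Lewis-acid ether cleavage in which magnesium bridges C4=O and the peri 5-O, so only that benzyl group is removed by bromide.

**Step 5**
Reactants: 8 7-(benzyloxy)-2-[4-(benzyloxy)phenyl]-5-hydroxy-4H-chromen-4-one
Product: 9 7-(benzyloxy)-2-[4-(benzyloxy)phenyl]-5-hydroxy-6-iodo-4H-chromen-4-one
Conditions: NIS (1.1 equiv), DMF, rt, dark
Reagents that add atoms: N-iodosuccinimide, O=C1CCC(=O)N1I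
Why: Electrophilic aromatic iodination of a 5-hydroxy-7-alkoxyflavone under neutral conditions goes ortho to the free phenol, at C6 between the two oxygens.

**Step 6**
Reactants: 9 7-(benzyloxy)-2-[4-(benzyloxy)phenyl]-5-hydroxy-6-iodo-4H-chromen-4-one
Product: 10 7-(benzyloxy)-2-[4-(benzyloxy)phenyl]-6-iodo-5-(methoxymethoxy)-4H-chromen-4-one
Conditions: NaH (1.3 equiv), MOMCl (1.5 equiv), DMF, 0 °C → rt
Reagents that add atoms: chloromethyl methyl ether, COCCl
Why: Irreversible deprotonation breaks the hydrogen bond and the small, reactive MOM chloride O-alkylates the hindered phenoxide (SN2), masking the phenol next to the coupling site.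

**Step 7**
Reactants: 2 1-[2,4-bis(benzyloxy)-6-hydroxyphenyl]ethan-1-one
Product: 11 1-[4,6-bis(benzyloxy)-2-hydroxy-3-iodophenyl]ethan-1-one
Conditions: NIS (1.05 equiv), DMF, 0 °C → rt, dark
Reagents that add atoms: N-iodosuccinimide, O=C1CCC(=O)N1I
Why: Electrophilic aromatic iodination of the phloroacetophenone ring occurs ortho to the free phenol (C3), as for the dimethyl ether analogue.

**Step 8**
Reactants: 11 1-[4,6-bis(benzyloxy)-2-hydroxy-3-iodophenyl]ethan-1-one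
Product: 12 1-[4,6-bis(benzyloxy)-3-iodo-2-(methoxymethoxy)phenyl]ethan-1-one
Conditions: NaH (1.1 equiv), DMF, 0 °C; then MOMCl (1.3 equiv), rt
Reagents that add atoms: chloromethyl methyl ether, COCCl
Why: One equivalent of base deprotonates only the phenol (far more acidic than the methyl ketone), and O-alkylation with MOM chloride follows (SN2).

**Step 9**
Reactants: 12 1-[4,6-bis(benzyloxy)-3-iodo-2-(methoxymethoxy)phenyl]ethan-1-one
Product: 13 1-[4,6-bis(benzyloxy)-2-(methoxymethoxy)-3-(4,4,5,5-tetramethyl-1,3,2-dioxaborolan-2-yl)phenyl]ethan-1-one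
Conditions: B2pin2 (2 equiv), Pd2(dba)3 (2.5 mol %), SPhos (10 mol %), KOAc (3 equiv), 1,4-dioxane, 100 °C
Reagents that add atoms: bis(pinacolato)diboron, CC1(C)OB(OC1(C)C)B1OC(C)(C)C(C)(C)O1
Why: Miyaura borylation with a bulky biarylphosphine tolerates the ketone and the two ortho substituents, and the weak base KOAc prevents homocoupling.

**Step 10**
Reactants: 10 7-(benzyloxy)-2-[4-(benzyloxy)phenyl]-6-iodo-5-(methoxymethoxy)-4H-chromen-4-one; 13 1-[4,6-bis(benzyloxy)-2-(methoxymethoxy)-3-(4,4,5,5-tetramethyl-1,3,2-dioxaborolan-2-yl)phenyl]ethan-1-one (1.5 equiv)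
Product: 14 6-[3-acetyl-4,6-bis(benzyloxy)-2-(methoxymethoxy)phenyl]-7-(benzyloxy)-2-[4-(benzyloxy)phenyl]-5-(methoxymethoxy)-4H-chromen-4-one
Conditions: Pd(OAc)2 (10 mol %), SPhos (20 mol %), K3PO4 (3 equiv), toluene/H2O (10:1), 100 °C, argon
Reagents that add atoms: none
Why: Suzuki–Miyaura coupling in which SPhos-ligated zerovalent palladium adds to the aryl iodide and forces transmetalation and reductive elimination to the tetra-ortho-substituted biaryl, formed as a racemic axis.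

**Step 11**
Reactants: 14 6-[3-acetyl-4,6-bis(benzyloxy)-2-(methoxymethoxy)phenyl]-7-(benzyloxy)-2-[4-(benzyloxy)phenyl]-5-(methoxymethoxy)-4H-chromen-4-one
Product: 15 6-[3-acetyl-4,6-bis(benzyloxy)-2-hydroxyphenyl]-7-(benzyloxy)-2-[4-(benzyloxy)phenyl]-5-hydroxy-4H-chromen-4-one
Conditions: 3 M HCl (aq), MeOH/THF, 50 °C
Reagents that add atoms: none
Why: Acid-catalysed acetal exchange removes both MOM groups, while benzyl ethers, the ketone and the flavone are inert to dilute acid at this temperature.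

**Step 12 (key step)**
Reactants: 15 6-[3-acetyl-4,6-bis(benzyloxy)-2-hydroxyphenyl]-7-(benzyloxy)-2-[4-(benzyloxy)phenyl]-5-hydroxy-4H-chromen-4-one; 16 4-methoxybenzaldehyde (1.5 equiv)
Product: 18 6-{4,6-bis(benzyloxy)-2-hydroxy-3-[(2E)-3-(4-methoxyphenyl)prop-2-enoyl]phenyl}-7-(benzyloxy)-2-[4-(benzyloxy)phenyl]-5-hydroxy-4H-chromen-4-one, via aldol adduct 17 (not isolated)
Conditions: KOH (50% aq, excess), EtOH/THF, rt, 48–72 h; then 1 M HCl
Reagents that add atoms: none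
Why: Intermolecular Claisen–Schmidt aldol condensation joins the biaryl ketone to the anisyl fragment and gives the E-chalcone after E1cB dehydration, the existing flavone being shielded from hydroxide as its 5-phenoxide.

**Step 13**
Reactants: 18 6-{4,6-bis(benzyloxy)-2-hydroxy-3-[(2E)-3-(4-methoxyphenyl)prop-2-enoyl]phenyl}-7-(benzyloxy)-2-[4-(benzyloxy)phenyl]-5-hydroxy-4H-chromen-4-one
Product: 20 5,7-bis(benzyloxy)-8-{7-(benzyloxy)-2-[4-(benzyloxy)phenyl]-5-hydroxy-4-oxo-4H-chromen-6-yl}-2-(4-methoxyphenyl)-4H-chromen-4-one, via flavanone 19 (not isolated)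
Conditions: I2 (0.1 equiv), DMSO, 120 °C; aq Na2S2O3 work-up
Reagents that add atoms: none
Why: Oxidative cyclisation of the 2'-hydroxychalcone (oxa-Michael, then iodine/DMSO dehydrogenation) closes through the only free acetophenone phenol, which lies next to the biaryl bond and so fixes the 8-linkage.

**Step 14**
Reactants: 20 5,7-bis(benzyloxy)-8-{7-(benzyloxy)-2-[4-(benzyloxy)phenyl]-5-hydroxy-4-oxo-4H-chromen-6-yl}-2-(4-methoxyphenyl)-4H-chromen-4-one
Product: 21 8-[5,7-dihydroxy-2-(4-hydroxyphenyl)-4-oxo-4H-chromen-6-yl]-5,7-dihydroxy-2-(4-methoxyphenyl)-4H-chromen-4-one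
Conditions: H2 (1 atm), 10% Pd/C, THF/MeOH, rt
Reagents that add atoms: none
Why: Catalytic hydrogenolysis cleaves the four aryl benzyl ethers and leaves the aryl methyl ether and the flavone C2=C3 bonds untouched.

## Compound list

1 | 2',4',6'-trihydroxyacetophenone | CC(=O)c1c(O)cc(O)cc1O | starting material
2 | 1-[2,4-bis(benzyloxy)-6-hydroxyphenyl]ethan-1-one | CC(=O)c1c(O)cc(OCc2ccccc2)cc1OCc1ccccc1 | intermediate
3 | 4-(benzyloxy)benzaldehyde | O=Cc1ccc(OCc2ccccc2)cc1 | starting material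
4 | 1-[2,4-bis(benzyloxy)-6-hydroxyphenyl]-3-[4-(benzyloxy)phenyl]-3-hydroxypropan-1-one (racemic, not isolated) | O=C(CC(O)c1ccc(OCc2ccccc2)cc1)c1c(O)cc(OCc2ccccc2)cc1OCc1ccccc1 | intermediate
5 | (2E)-1-[2,4-bis(benzyloxy)-6-hydroxyphenyl]-3-[4-(benzyloxy)phenyl]prop-2-en-1-one | O=C(/C=C/c1ccc(OCc2ccccc2)cc1)c1c(O)cc(OCc2ccccc2)cc1OCc1ccccc1 | intermediate
6 | 5,7-bis(benzyloxy)-2-[4-(benzyloxy)phenyl]-2,3-dihydro-4H-chromen-4-one (racemic, not isolated) | O=C1CC(c2ccc(OCc3ccccc3)cc2)Oc2cc(OCc3ccccc3)cc(OCc3ccccc3)c21 | intermediate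
7 | 5,7-bis(benzyloxy)-2-[4-(benzyloxy)phenyl]-4H-chromen-4-one | O=c1cc(-c2ccc(OCc3ccccc3)cc2)oc2cc(OCc3ccccc3)cc(OCc3ccccc3)c12 | intermediate
8 | 7-(benzyloxy)-2-[4-(benzyloxy)phenyl]-5-hydroxy-4H-chromen-4-one | O=c1cc(-c2ccc(OCc3ccccc3)cc2)oc2cc(OCc3ccccc3)cc(O)c12 | intermediate
9 | 7-(benzyloxy)-2-[4-(benzyloxy)phenyl]-5-hydroxy-6-iodo-4H-chromen-4-one | O=c1cc(-c2ccc(OCc3ccccc3)cc2)oc2cc(OCc3ccccc3)c(I)c(O)c12 | intermediate
10 | 7-(benzyloxy)-2-[4-(benzyloxy)phenyl]-6-iodo-5-(methoxymethoxy)-4H-chromen-4-one | COCOc1c(I)c(OCc2ccccc2)cc2oc(-c3ccc(OCc4ccccc4)cc3)cc(=O)c12 | intermediate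
11 | 1-[4,6-bis(benzyloxy)-2-hydroxy-3-iodophenyl]ethan-1-one | CC(=O)c1c(O)c(I)c(OCc2ccccc2)cc1OCc1ccccc1 | intermediate
12 | 1-[4,6-bis(benzyloxy)-3-iodo-2-(methoxymethoxy)phenyl]ethan-1-one | CC(=O)c1c(OCOC)c(I)c(OCc2ccccc2)cc1OCc1ccccc1 | intermediate
13 | 1-[4,6-bis(benzyloxy)-2-(methoxymethoxy)-3-(4,4,5,5-tetramethyl-1,3,2-dioxaborolan-2-yl)phenyl]ethan-1-one | CC(=O)c1c(OCOC)c(B2OC(C)(C)C(C)(C)O2)c(OCc2ccccc2)cc1OCc1ccccc1 | intermediate
14 | 6-[3-acetyl-4,6-bis(benzyloxy)-2-(methoxymethoxy)phenyl]-7-(benzyloxy)-2-[4-(benzyloxy)phenyl]-5-(methoxymethoxy)-4H-chromen-4-one (racemic axis) | CC(=O)c1c(OCOC)c(-c2c(OCc3ccccc3)cc3oc(-c4ccc(OCc5ccccc5)cc4)cc(=O)c3c2OCOC)c(OCc2ccccc2)cc1OCc1ccccc1 | intermediate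
15 | 6-[3-acetyl-4,6-bis(benzyloxy)-2-hydroxyphenyl]-7-(benzyloxy)-2-[4-(benzyloxy)phenyl]-5-hydroxy-4H-chromen-4-one | CC(=O)c1c(O)c(-c2c(OCc3ccccc3)cc3oc(-c4ccc(OCc5ccccc5)cc4)cc(=O)c3c2O)c(OCc2ccccc2)cc1OCc1ccccc1 | intermediate
16 | 4-methoxybenzaldehyde | COc1ccc(C=O)cc1 | starting material
17 | 6-{4,6-bis(benzyloxy)-2-hydroxy-3-[3-hydroxy-3-(4-methoxyphenyl)propanoyl]phenyl}-7-(benzyloxy)-2-[4-(benzyloxy)phenyl]-5-hydroxy-4H-chromen-4-one (stereoisomer mixture, not isolated) | COc1ccc(C(O)CC(=O)c2c(O)c(-c3c(OCc4ccccc4)cc4oc(-c5ccc(OCc6ccccc6)cc5)cc(=O)c4c3O)c(OCc3ccccc3)cc2OCc2ccccc2)cc1 | intermediate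
18 | 6-{4,6-bis(benzyloxy)-2-hydroxy-3-[(2E)-3-(4-methoxyphenyl)prop-2-enoyl]phenyl}-7-(benzyloxy)-2-[4-(benzyloxy)phenyl]-5-hydroxy-4H-chromen-4-one | COc1ccc(/C=C/C(=O)c2c(O)c(-c3c(OCc4ccccc4)cc4oc(-c5ccc(OCc6ccccc6)cc5)cc(=O)c4c3O)c(OCc3ccccc3)cc2OCc2ccccc2)cc1 | intermediate
19 | 5,7-bis(benzyloxy)-8-{7-(benzyloxy)-2-[4-(benzyloxy)phenyl]-5-hydroxy-4-oxo-4H-chromen-6-yl}-2-(4-methoxyphenyl)-2,3-dihydro-4H-chromen-4-one (stereoisomer mixture, not isolated) | COc1ccc(C2CC(=O)c3c(OCc4ccccc4)cc(OCc4ccccc4)c(-c4c(OCc5ccccc5)cc5oc(-c6ccc(OCc7ccccc7)cc6)cc(=O)c5c4O)c3O2)cc1 | intermediate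
20 | 5,7-bis(benzyloxy)-8-{7-(benzyloxy)-2-[4-(benzyloxy)phenyl]-5-hydroxy-4-oxo-4H-chromen-6-yl}-2-(4-methoxyphenyl)-4H-chromen-4-one | COc1ccc(-c2cc(=O)c3c(OCc4ccccc4)cc(OCc4ccccc4)c(-c4c(OCc5ccccc5)cc5oc(-c6ccc(OCc7ccccc7)cc6)cc(=O)c5c4O)c3o2)cc1 | intermediate
21 | 8-[5,7-dihydroxy-2-(4-hydroxyphenyl)-4-oxo-4H-chromen-6-yl]-5,7-dihydroxy-2-(4-methoxyphenyl)-4H-chromen-4-one | COc1ccc(-c2cc(=O)c3c(O)cc(O)c(-c4c(O)cc5oc(-c6ccc(O)cc6)cc(=O)c5c4O)c3o2)cc1 | target

## Summary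

Total step count: 14.
Longest linear sequence: 11 steps (steps 1, 2, 3, 4, 5, 6, 10, 11, 12, 13, 14, from 1 to 21). The boronate branch (steps 7, 8, 9) joins at step 10.

Three steps most likely to fail:

**Step 10 (Suzuki coupling to a tetra-ortho-substituted biaryl).** The electron-rich, doubly ortho-oxygenated boronate 13 may protodeboronate faster than it transmetalates. The fallback replaces boron by zinc and sets out from iodide 12. Direct zinc insertion (Zn dust, LiCl, THF, 50 °C), which tolerates the ketone, gives [3-acetyl-4,6-bis(benzyloxy)-2-(methoxymethoxy)phenyl]zinc iodide F1. Negishi coupling of this with iodoflavone 10 (Pd2(dba)3, RuPhos, THF/NMP, 70 °C) runs without base or water and comes back to the route at 14.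

**Step 9 (borylation of the hindered, ketone-bearing iodide).** Reduction of the C–I bond or low conversion would leave no nucleophile. The fallback swaps the roles of the partners and sets out from iodoflavone 10. Borylation (B2pin2, Pd2(dba)3, SPhos, KOAc, 1,4-dioxane, 100 °C) gives 7-(benzyloxy)-2-[4-(benzyloxy)phenyl]-5-(methoxymethoxy)-6-(4,4,5,5-tetramethyl-1,3,2-dioxaborolan-2-yl)-4H-chromen-4-one F2. This is coupled with the bench-stable iodide 12 (Pd(OAc)2, SPhos, K3PO4, toluene/H2O, 100 °C) and comes back to the route at 14.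

**Step 12 (late aldol on a hindered ketone next to a base-sensitive flavone).** Slow enolisation or hydroxide attack on the existing pyranone could erode the yield. The fallback changes the carbonyl partner and the oxidation level and sets out from ketone 15. The trilithio species (LiN(SiMe3)2, 5 equiv, THF, −78 → −10 °C) is C-acylated with 4-methoxybenzoyl chloride in an intermolecular Claisen condensation, the lithium phenoxides being poor acyl acceptors at this temperature. This gives 1-{4,6-bis(benzyloxy)-3-{7-(benzyloxy)-2-[4-(benzyloxy)phenyl]-5-hydroxy-4-oxo-4H-chromen-6-yl}-2-hydroxyphenyl}-3-(4-methoxyphenyl)propane-1,3-dione F3. Acid-catalysed cyclodehydration (TsOH·H2O, toluene, 80 °C) then gives the flavone directly and comes back to the route at 20, bypassing 18 and the iodine/DMSO step.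

## Further compounds

F1 | step 10 | [3-acetyl-4,6-bis(benzyloxy)-2-(methoxymethoxy)phenyl]zinc iodide | CC(=O)c1c(OCOC)c([Zn]I)c(OCc2ccccc2)cc1OCc1ccccc1
F2 | step 9 | 7-(benzyloxy)-2-[4-(benzyloxy)phenyl]-5-(methoxymethoxy)-6-(4,4,5,5-tetramethyl-1,3,2-dioxaborolan-2-yl)-4H-chromen-4-one | COCOc1c(B2OC(C)(C)C(C)(C)O2)c(OCc2ccccc2)cc2oc(-c3ccc(OCc4ccccc4)cc3)cc(=O)c12
F3 | step 12 | 1-{4,6-bis(benzyloxy)-3-{7-(benzyloxy)-2-[4-(benzyloxy)phenyl]-5-hydroxy-4-oxo-4H-chromen-6-yl}-2-hydroxyphenyl}-3-(4-methoxyphenyl)propane-1,3-dione | COc1ccc(C(=O)CC(=O)c2c(O)c(-c3c(OCc4ccccc4)cc4oc(-c5ccc(OCc6ccccc6)cc5)cc(=O)c4c3O)c(OCc3ccccc3)cc2OCc2ccccc2)cc1
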